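**Retrosynthetic overview**
1. Target 42 ⇐ alcohol 39: O8 methacryloylation and removal of two silyl ethers come last; no ring is formed after the key step.
2. 39 ⇐ seco enal–allylboronate 36: the ten-membered carbocycle is closed first (C6–C7) and the trans-fused α-methylene-γ-butyrolactone second, in the same flask (new macrocyclising allylboration–lactonisation).
3. 36 ⇐ ynoate 31 ⇐ aldehyde 26: the geometry-defined 2-(methoxycarbonyl)allylboronate comes from syn hydroalumination and borylmethylation of an ynoate.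
4. 25 ⇐ alkene 15 + vinyl iodide 23 (from but-2-yne-1,4-diol): C3–C4 bond by B-alkyl Suzuki–Miyaura coupling, which fixes the C4=C5 geometry.
5. 15 ⇐ lactone 1: C8 from the chiral pool; C10 by allylation, then kinetic protonation of the lactone enolate.

Assumption: atom labels use germacrane numbering (ring C1–C10, lactone C11–C13, C14 on C10, C15 on C4); compound 1 and all numbered reagents are taken as commercial, and LiN(i-Pr)2, 9-BBN and i-Bu2AlH are used as commercial solutions.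

**Route**

Step 1
Reactants: 1 (R)-5-(hydroxymethyl)dihydrofuran-2(3H)-one; 2 trityl chloride
Product: 3 (R)-5-((trityloxy)methyl)dihydrofuran-2(3H)-one
Conditions: TrCl, Et3N, DMAP (cat.), CH2Cl2, rt
Reagents that add atoms: trityl chloride 2, ClC(c1ccccc1)(c1ccccc1)c1ccccc1
Why: O-tritylation of the primary alcohol installs the bulky group that later shields one face of the lactone, and the C8 stereocentre is taken unchanged from the chiral pool.

Step 2
Reactants: 3 (R)-5-((trityloxy)methyl)dihydrofuran-2(3H)-one; 4 allyl bromide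
Product: 6 (3S,5R)-3-allyl-5-((trityloxy)methyl)dihydrofuran-2(3H)-one, via lithium lactone enolate 5 (not isolated)
Conditions: LiN(i-Pr)2, THF, −78 °C; then allyl bromide, −78 → −40 °C
Reagents that add atoms: allyl bromide 4, C=CCBr
Why: Enolate alkylation brings in C1–C3, the allyl group entering anti to the trityloxymethyl group to give the 3,5-trans lactone that is corrected in the next step.

Step 3
Reactants: 6 (3S,5R)-3-allyl-5-((trityloxy)methyl)dihydrofuran-2(3H)-one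
Product: 8 (3R,5R)-3-allyl-5-((trityloxy)methyl)dihydrofuran-2(3H)-one, via lithium allyl-lactone enolate 7 (not isolated)
Conditions: LiN(i-Pr)2, THF, −78 °C; then sat. aq. Na2SO4, −78 °C
Reagents that add atoms: none
Why: Deprotonation–kinetic protonation epimerisation, in which the proton is delivered to the planar enolate anti to CH2OTr so that the allyl group ends cis to it, sets C10 (R) relative to C8; the minor trans isomer is separated and recycled.

Step 4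
Reactants: 8 (3R,5R)-3-allyl-5-((trityloxy)methyl)dihydrofuran-2(3H)-one
Product: 9 (2R,4R)-2-allyl-5-(trityloxy)pentane-1,4-diol
Conditions: LiAlH4, THF, 0 °C → rt
Reagents that add atoms: none
Why: Hydride reduction of the lactone gives the 1,4-diol (primary O14, secondary O8) without touching either stereocentre.

Step 5
Reactants: 9 (2R,4R)-2-allyl-5-(trityloxy)pentane-1,4-diol; 10 tert-butyldiphenylsilyl chloride
Product: 11 (2R,4R)-4-(((tert-butyldiphenylsilyl)oxy)methyl)-1-(trityloxy)hept-6-en-2-ol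
Conditions: TBDPSCl (1.05 equiv), imidazole, CH2Cl2, 0 °C
Reagents that add atoms: tert-butyldiphenylsilyl chloride 10, CC(C)(C)[Si](Cl)(c1ccccc1)c1ccccc1
Why: Chemoselective silylation of the primary hydroxyl over the hindered secondary one protects O14 until the last step.

Step 6
Reactants: 11 (2R,4R)-4-(((tert-butyldiphenylsilyl)oxy)methyl)-1-(trityloxy)hept-6-en-2-ol; 12 4-methoxybenzyl chloride
Product: 14 tert-butyl(((2R,4R)-2-allyl-4-((4-methoxybenzyl)oxy)-5-(trityloxy)pentyl)oxy)diphenylsilane, via sodium alkoxide 13 (not isolated)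
Conditions: NaH, THF/DMF, 0 °C; then PMBCl, Bu4NI (cat.), 0 °C → rt
Reagents that add atoms: 4-methoxybenzyl chloride 12, COc1ccc(CCl)cc1
Why: Williamson etherification protects O8 as a PMB ether that is orthogonal to the silyl and trityl ethers.

Step 7
Reactants: 14 tert-butyl(((2R,4R)-2-allyl-4-((4-methoxybenzyl)oxy)-5-(trityloxy)pentyl)oxy)diphenylsilane
Product: 15 (2R,4R)-4-(((tert-butyldiphenylsilyl)oxy)methyl)-2-((4-methoxybenzyl)oxy)hept-6-en-1-ol
Conditions: TsOH·H2O (cat.), MeOH/CH2Cl2, 0 °C → rt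
Reagents that add atoms: none
Why: Acid-catalysed methanolysis removes the trityl ether while the TBDPS and PMB ethers survive, and it is done before any acid-labile silyl ether is in the molecule.

Step 8
Reactants: 16 but-2-yne-1,4-diol; 17 tributyltin hydride
Product: 18 (E)-2-(tributylstannyl)but-2-ene-1,4-diol
Conditions: Bu3SnH, PdCl2(PPh3)2 (2 mol %), THF, rt
Reagents that add atoms: tributyltin hydride 17, CCCC[SnH](CCCC)CCCC
Why: Palladium-catalysed syn-hydrostannation of the symmetrical alkyne gives a single regio- and stereoisomer in which the two CH2OH groups are cis.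

Step 9
Reactants: 18 (E)-2-(tributylstannyl)but-2-ene-1,4-diol; 19 tert-butyldimethylsilyl chloride
Product: 20 (E)-4-((tert-butyldimethylsilyl)oxy)-2-(tributylstannyl)but-2-en-1-ol
Conditions: TBSCl (1.0 equiv), imidazole, CH2Cl2, −20 °C
Reagents that add atoms: tert-butyldimethylsilyl chloride 19, CC(C)(C)[Si](C)(C)Cl
Why: Sterically controlled monosilylation takes place at the hydroxyl remote from the bulky Bu3Sn group, which is the future O6.

Step 10
Reactants: 20 (E)-4-((tert-butyldimethylsilyl)oxy)-2-(tributylstannyl)but-2-en-1-ol; 10 tert-butyldiphenylsilyl chloride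
Product: 21 (E)-tert-butyl((4-((tert-butyldimethylsilyl)oxy)-2-(tributylstannyl)but-2-en-1-yl)oxy)diphenylsilane
Conditions: TBDPSCl, imidazole, DMF, rt
Reagents that add atoms: tert-butyldiphenylsilyl chloride 10, CC(C)(C)[Si](Cl)(c1ccccc1)c1ccccc1
Why: Silylation of the remaining hydroxyl (future O15) with the more robust group differentiates the two oxygens.

Step 11
Reactants: 21 (E)-tert-butyl((4-((tert-butyldimethylsilyl)oxy)-2-(tributylstannyl)but-2-en-1-yl)oxy)diphenylsilane; 22 iodine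
Product: 23 (E)-tert-butyl((4-((tert-butyldimethylsilyl)oxy)-2-iodobut-2-en-1-yl)oxy)diphenylsilane
Conditions: I2, CH2Cl2, 0 °C
Reagents that add atoms: iodine 22, [I][I]
Why: Iododestannylation with retention of alkene geometry gives the vinyl iodide in which iodine is trans to C6.

Step 12
Reactants: 15 (2R,4R)-4-(((tert-butyldiphenylsilyl)oxy)methyl)-2-((4-methoxybenzyl)oxy)hept-6-en-1-ol; 23 (E)-tert-butyl((4-((tert-butyldimethylsilyl)oxy)-2-iodobut-2-en-1-yl)oxy)diphenylsilane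
Product: 25 (2R,4R,8Z)-10-((tert-butyldimethylsilyl)oxy)-4,8-bis(((tert-butyldiphenylsilyl)oxy)methyl)-2-((4-methoxybenzyl)oxy)dec-8-en-1-ol, via B-alkyl-9-BBN borane 24 (not isolated)
Conditions: 9-BBN (2.4 equiv), THF, rt; then 23, PdCl2(dppf) (5 mol %), AsPh3, Cs2CO3, DMF/H2O, rt
Reagents that add atoms: vinyl iodide 23, CC(C)(C)[Si](C)(C)OC/C=C(/I)CO[Si](c1ccccc1)(c1ccccc1)C(C)(C)C
Why: Anti-Markovnikov hydroboration of the terminal alkene and B-alkyl Suzuki–Miyaura coupling with retention at the vinyl iodide form C3–C4 and fix the C4=C5 geometry (C3 trans to C6), the free hydroxyl being carried as its borinate and released on work-up.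

Step 13
Reactants: 25 (2R,4R,8Z)-10-((tert-butyldimethylsilyl)oxy)-4,8-bis(((tert-butyldiphenylsilyl)oxy)methyl)-2-((4-methoxybenzyl)oxy)dec-8-en-1-ol
Product: 26 (2R,4R,8Z)-10-((tert-butyldimethylsilyl)oxy)-4,8-bis(((tert-butyldiphenylsilyl)oxy)methyl)-2-((4-methoxybenzyl)oxy)dec-8-enal
Conditions: Dess–Martin periodinane, pyridine, CH2Cl2, 0 °C → rt
Reagents that add atoms: none
Why: Dess–Martin oxidation gives the α-alkoxy aldehyde under buffered conditions that do not epimerise C8.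

Step 14
Reactants: 26 (2R,4R,8Z)-10-((tert-butyldimethylsilyl)oxy)-4,8-bis(((tert-butyldiphenylsilyl)oxy)methyl)-2-((4-methoxybenzyl)oxy)dec-8-enal; 27 dimethyl (1-diazo-2-oxopropyl)phosphonate
Product: 28 (3R,5R,9Z)-11-((tert-butyldimethylsilyl)oxy)-5,9-bis(((tert-butyldiphenylsilyl)oxy)methyl)-3-((4-methoxybenzyl)oxy)undec-9-en-1-yne
Conditions: K2CO3, MeOH, 0 °C → rt
Reagents that add atoms: dimethyl (1-diazo-2-oxopropyl)phosphonate 27, COP(=O)(OC)C(=[N+]=[N-])C(C)=O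
Why: Ohira–Bestmann (Seyferth–Gilbert type) homologation converts the aldehyde into the terminal alkyne and adds C11.

Step 15
Reactants: 28 (3R,5R,9Z)-11-((tert-butyldimethylsilyl)oxy)-5,9-bis(((tert-butyldiphenylsilyl)oxy)methyl)-3-((4-methoxybenzyl)oxy)undec-9-en-1-yne; 29 methyl chloroformate
Product: 31 methyl (4R,6R,10Z)-12-((tert-butyldimethylsilyl)oxy)-6,10-bis(((tert-butyldiphenylsilyl)oxy)methyl)-4-((4-methoxybenzyl)oxy)dodec-10-en-2-ynoate, via lithium acetylide 30 (not isolated)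
Conditions: n-BuLi, THF, −78 °C; then ClCO2Me, −78 → −20 °C
Reagents that add atoms: methyl chloroformate 29, COC(=O)Cl
Why: Acylation of the lithium acetylide adds C12 and gives the ynoate needed for the conjugate hydrometalation.

Step 16
Reactants: 31 methyl (4R,6R,10Z)-12-((tert-butyldimethylsilyl)oxy)-6,10-bis(((tert-butyldiphenylsilyl)oxy)methyl)-4-((4-methoxybenzyl)oxy)dodec-10-en-2-ynoate; 32 2-(iodomethyl)-4,4,5,5-tetramethyl-1,3,2-dioxaborolane
Product: 34 methyl (2Z,4R,6R,10Z)-12-((tert-butyldimethylsilyl)oxy)-6,10-bis(((tert-butyldiphenylsilyl)oxy)methyl)-4-((4-methoxybenzyl)oxy)-2-((4,4,5,5-tetramethyl-1,3,2-dioxaborolan-2-yl)methyl)dodeca-2,10-dienoate, via alpha-alumino enoate 33 (not isolated)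
Conditions: i-Bu2AlH, HMPA, THF, 0 °C; then ICH2Bpin, 0 °C → rt
Reagents that add atoms: 2-(iodomethyl)-4,4,5,5-tetramethyl-1,3,2-dioxaborolane 32, CC1(C)OB(CI)OC1(C)C
Why: Syn conjugate hydroalumination of the ynoate and C-alkylation of the vinylalane by the iodomethylboronate (boron ate complex, then 1,2-shift with loss of iodide) give the 2-(methoxycarbonyl)allylboronate with H7 and CH2B cis, that is with C8 cis to the ester.

Step 17
Reactants: 34 methyl (2Z,4R,6R,10Z)-12-((tert-butyldimethylsilyl)oxy)-6,10-bis(((tert-butyldiphenylsilyl)oxy)methyl)-4-((4-methoxybenzyl)oxy)-2-((4,4,5,5-tetramethyl-1,3,2-dioxaborolan-2-yl)methyl)dodeca-2,10-dienoate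
Product: 35 methyl (2Z,4R,6R,10Z)-6,10-bis(((tert-butyldiphenylsilyl)oxy)methyl)-12-hydroxy-4-((4-methoxybenzyl)oxy)-2-((4,4,5,5-tetramethyl-1,3,2-dioxaborolan-2-yl)methyl)dodeca-2,10-dienoate
Conditions: PPTS, MeOH/CH2Cl2, rt
Reagents that add atoms: none
Why: Mild acid methanolysis cleaves the primary allylic TBS ether selectively in the presence of the TBDPS ethers, the PMB ether and the pinacol boronate.

Step 18
Reactants: 35 methyl (2Z,4R,6R,10Z)-6,10-bis(((tert-butyldiphenylsilyl)oxy)methyl)-12-hydroxy-4-((4-methoxybenzyl)oxy)-2-((4,4,5,5-tetramethyl-1,3,2-dioxaborolan-2-yl)methyl)dodeca-2,10-dienoate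
Product: 36 methyl (2Z,4R,6R,10Z)-6,10-bis(((tert-butyldiphenylsilyl)oxy)methyl)-4-((4-methoxybenzyl)oxy)-12-oxo-2-((4,4,5,5-tetramethyl-1,3,2-dioxaborolan-2-yl)methyl)dodeca-2,10-dienoate
Conditions: MnO2, CH2Cl2, rt
Reagents that add atoms: none
Why: Chemoselective allylic oxidation gives the enal without isomerising the C4=C5 bond or consuming the deactivated allylboronate, which does not add to aldehydes at room temperature without a catalyst.

Step 19
Reactants: 36 methyl (2Z,4R,6R,10Z)-6,10-bis(((tert-butyldiphenylsilyl)oxy)methyl)-4-((4-methoxybenzyl)oxy)-12-oxo-2-((4,4,5,5-tetramethyl-1,3,2-dioxaborolan-2-yl)methyl)dodeca-2,10-dienoate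
Product: 38 (3aS,4R,6R,10Z,11aS)-6,10-bis(((tert-butyldiphenylsilyl)oxy)methyl)-4-((4-methoxybenzyl)oxy)-3-methylene-3a,4,5,6,7,8,9,11a-octahydrocyclodeca[b]furan-2(3H)-one, via cyclic O-boryl hydroxy ester 37 (not isolated)
Conditions: Sc(OTf)3 (20 mol %), toluene, 0.001 M (syringe-pump addition), 40 °C
Reagents that add atoms: none
Why: Proposed new method: a Sc(OTf)3-catalysed macrocyclising allylboration of a 2-(methoxycarbonyl)allyl pinacolboronate onto a tethered enal with in situ lactonisation, which has not been shown for a medium ring; the Lewis acid binds a pinacolate oxygen and makes boron electrophilic enough to take the aldehyde into a closed six-membered chair transition state, the fixed boronate geometry (C8 trans to CH2B) puts C5 and C8 both equatorial and so gives the anti, 6,7-trans adduct stereospecifically (C6 S), the C8 stereocentre sets C7 (S) because with H8 eclipsing the ester-bearing alkene (allylic 1,3-strain) the tether through C9 lies on the attacking face and the PMB ether is anti to the new bond, and the O6 borate 37 then lactonises onto the methyl ester with loss of MeOBpin; the closest known reaction type is the intermolecular Lewis-acid-catalysed allylboration–lactonisation of 2-alkoxycarbonyl allylboronates with aldehydes, whereas Barbier-type closures with equilibrating allylchromium or allylzinc species tend to give the 6,7-cis lactone.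

Step 20
Reactants: 38 (3aS,4R,6R,10Z,11aS)-6,10-bis(((tert-butyldiphenylsilyl)oxy)methyl)-4-((4-methoxybenzyl)oxy)-3-methylene-3a,4,5,6,7,8,9,11a-octahydrocyclodeca[b]furan-2(3H)-one
Product: 39 (3aS,4R,6R,10Z,11aS)-6,10-bis(((tert-butyldiphenylsilyl)oxy)methyl)-4-hydroxy-3-methylene-3a,4,5,6,7,8,9,11a-octahydrocyclodeca[b]furan-2(3H)-one
Conditions: DDQ, CH2Cl2/pH 7 buffer, 0 °C → rt
Reagents that add atoms: none
Why: Oxidative cleavage of the PMB ether frees O8 alone, under neutral conditions that spare the silyl ethers and the α-methylene lactone.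

Step 21
Reactants: 39 (3aS,4R,6R,10Z,11aS)-6,10-bis(((tert-butyldiphenylsilyl)oxy)methyl)-4-hydroxy-3-methylene-3a,4,5,6,7,8,9,11a-octahydrocyclodeca[b]furan-2(3H)-one; 40 methacryloyl chloride
Product: 41 (3aS,4R,6R,10Z,11aS)-6,10-bis(((tert-butyldiphenylsilyl)oxy)methyl)-3-methylene-2-oxo-2,3,3a,4,5,6,7,8,9,11a-decahydrocyclodeca[b]furan-4-yl methacrylate
Conditions: methacryloyl chloride, Et3N, DMAP (cat.), CH2Cl2, 0 °C
Reagents that add atoms: methacryloyl chloride 40, CC(=C)C(=O)Cl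
Why: O-acylation of the only free hydroxyl installs the methacrylate with retention at C8.

Step 22
Reactants: 41 (3aS,4R,6R,10Z,11aS)-6,10-bis(((tert-butyldiphenylsilyl)oxy)methyl)-3-methylene-2-oxo-2,3,3a,4,5,6,7,8,9,11a-decahydrocyclodeca[b]furan-4-yl methacrylate
Product: 42 (3aS,4R,6R,10Z,11aS)-6,10-bis(hydroxymethyl)-3-methylene-2-oxo-2,3,3a,4,5,6,7,8,9,11a-decahydrocyclodeca[b]furan-4-yl methacrylate
Conditions: HF·pyridine, pyridine, THF, 0 °C → rt
Reagents that add atoms: none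
Why: Buffered fluoride desilylation removes both primary TBDPS ethers without base, so the methacrylate, the allylic lactone and the α-methylene group are left intact.

**Compound list**

1 | (R)-5-(hydroxymethyl)dihydrofuran-2(3H)-one | O=C1O[C@@H](CO)CC1 | starting material
2 | trityl chloride | ClC(c1ccccc1)(c1ccccc1)c1ccccc1 | starting material
3 | (R)-5-((trityloxy)methyl)dihydrofuran-2(3H)-one | O=C1O[C@@H](COC(c2ccccc2)(c2ccccc2)c2ccccc2)CC1 | intermediate
4 | allyl bromide | C=CCBr | starting material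
5 | lithium enolate of 3, lithium (R)-5-((trityloxy)methyl)-4,5-dihydrofuran-2-olate | [Li]OC1=CC[C@H](COC(c2ccccc2)(c2ccccc2)c2ccccc2)O1 | intermediate
6 | (3S,5R)-3-allyl-5-((trityloxy)methyl)dihydrofuran-2(3H)-one (allyl trans to CH2OTr) | O=C1O[C@@H](COC(c2ccccc2)(c2ccccc2)c2ccccc2)C[C@@H]1CC=C | intermediate
7 | lithium enolate of 6, lithium (R)-3-allyl-5-((trityloxy)methyl)-4,5-dihydrofuran-2-olate | [Li]OC1=C(CC=C)C[C@H](COC(c2ccccc2)(c2ccccc2)c2ccccc2)O1 | intermediate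
8 | (3R,5R)-3-allyl-5-((trityloxy)methyl)dihydrofuran-2(3H)-one (allyl cis to CH2OTr) | O=C1O[C@@H](COC(c2ccccc2)(c2ccccc2)c2ccccc2)C[C@H]1CC=C | intermediate
9 | (2R,4R)-2-allyl-5-(trityloxy)pentane-1,4-diol | C(c1ccccc1)(c1ccccc1)(c1ccccc1)OC[C@H](O)C[C@H](CO)CC=C | intermediate
10 | tert-butyldiphenylsilyl chloride | CC(C)(C)[Si](Cl)(c1ccccc1)c1ccccc1 | starting material
11 | (2R,4R)-4-(((tert-butyldiphenylsilyl)oxy)methyl)-1-(trityloxy)hept-6-en-2-ol | C(c1ccccc1)(c1ccccc1)(c1ccccc1)OC[C@H](O)C[C@H](CO[Si](c1ccccc1)(c1ccccc1)C(C)(C)C)CC=C | intermediate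
12 | 4-methoxybenzyl chloride | COc1ccc(CCl)cc1 | starting material
13 | sodium alkoxide of 11, sodium (2R,4R)-4-(((tert-butyldiphenylsilyl)oxy)methyl)-1-(trityloxy)hept-6-en-2-olate | C(c1ccccc1)(c1ccccc1)(c1ccccc1)OC[C@H](O[Na])C[C@H](CO[Si](c1ccccc1)(c1ccccc1)C(C)(C)C)CC=C | intermediate
14 | tert-butyl(((2R,4R)-2-allyl-4-((4-methoxybenzyl)oxy)-5-(trityloxy)pentyl)oxy)diphenylsilane | C(c1ccccc1)(c1ccccc1)(c1ccccc1)OC[C@H](OCc1ccc(OC)cc1)C[C@H](CO[Si](c1ccccc1)(c1ccccc1)C(C)(C)C)CC=C | intermediate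
15 | (2R,4R)-4-(((tert-butyldiphenylsilyl)oxy)methyl)-2-((4-methoxybenzyl)oxy)hept-6-en-1-ol | OC[C@H](OCc1ccc(OC)cc1)C[C@H](CO[Si](c1ccccc1)(c1ccccc1)C(C)(C)C)CC=C | intermediate
16 | but-2-yne-1,4-diol | OCC#CCO | starting material
17 | tributyltin hydride | CCCC[SnH](CCCC)CCCC | starting material
18 | (E)-2-(tributylstannyl)but-2-ene-1,4-diol | OC/C=C(/[Sn](CCCC)(CCCC)CCCC)CO | intermediate
19 | tert-butyldimethylsilyl chloride | CC(C)(C)[Si](C)(C)Cl | starting material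
20 | (E)-4-((tert-butyldimethylsilyl)oxy)-2-(tributylstannyl)but-2-en-1-ol | CC(C)(C)[Si](C)(C)OC/C=C(/[Sn](CCCC)(CCCC)CCCC)CO | intermediate
21 | (E)-tert-butyl((4-((tert-butyldimethylsilyl)oxy)-2-(tributylstannyl)but-2-en-1-yl)oxy)diphenylsilane | CC(C)(C)[Si](C)(C)OC/C=C(/[Sn](CCCC)(CCCC)CCCC)CO[Si](c1ccccc1)(c1ccccc1)C(C)(C)C | intermediate
22 | iodine | [I][I] | starting material
23 | (E)-tert-butyl((4-((tert-butyldimethylsilyl)oxy)-2-iodobut-2-en-1-yl)oxy)diphenylsilane | CC(C)(C)[Si](C)(C)OC/C=C(/I)CO[Si](c1ccccc1)(c1ccccc1)C(C)(C)C | intermediate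
24 | B-alkyl-9-BBN borane of 15 (C3 bound to boron, O7 carried as its 9-BBN borinate, 2R,4R as in 15) | O(B1C2CCCC1CCC2)C[C@H](OCc1ccc(OC)cc1)C[C@H](CO[Si](c1ccccc1)(c1ccccc1)C(C)(C)C)CCCB1C2CCCC1CCC2 | intermediate
25 | (2R,4R,8Z)-10-((tert-butyldimethylsilyl)oxy)-4,8-bis(((tert-butyldiphenylsilyl)oxy)methyl)-2-((4-methoxybenzyl)oxy)dec-8-en-1-ol | OC[C@H](OCc1ccc(OC)cc1)C[C@H](CO[Si](c1ccccc1)(c1ccccc1)C(C)(C)C)CCC/C(CO[Si](c1ccccc1)(c1ccccc1)C(C)(C)C)=C/CO[Si](C)(C)C(C)(C)C | intermediate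
26 | (2R,4R,8Z)-10-((tert-butyldimethylsilyl)oxy)-4,8-bis(((tert-butyldiphenylsilyl)oxy)methyl)-2-((4-methoxybenzyl)oxy)dec-8-enal | O=C[C@H](OCc1ccc(OC)cc1)C[C@H](CO[Si](c1ccccc1)(c1ccccc1)C(C)(C)C)CCC/C(CO[Si](c1ccccc1)(c1ccccc1)C(C)(C)C)=C/CO[Si](C)(C)C(C)(C)C | intermediate
27 | dimethyl (1-diazo-2-oxopropyl)phosphonate | COP(=O)(OC)C(=[N+]=[N-])C(C)=O | starting material
28 | (3R,5R,9Z)-11-((tert-butyldimethylsilyl)oxy)-5,9-bis(((tert-butyldiphenylsilyl)oxy)methyl)-3-((4-methoxybenzyl)oxy)undec-9-en-1-yne | C#C[C@H](OCc1ccc(OC)cc1)C[C@H](CO[Si](c1ccccc1)(c1ccccc1)C(C)(C)C)CCC/C(CO[Si](c1ccccc1)(c1ccccc1)C(C)(C)C)=C/CO[Si](C)(C)C(C)(C)C | intermediate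
29 | methyl chloroformate | COC(=O)Cl | starting material
30 | lithium acetylide of 28 | [Li]C#C[C@H](OCc1ccc(OC)cc1)C[C@H](CO[Si](c1ccccc1)(c1ccccc1)C(C)(C)C)CCC/C(CO[Si](c1ccccc1)(c1ccccc1)C(C)(C)C)=C/CO[Si](C)(C)C(C)(C)C | intermediate
31 | methyl (4R,6R,10Z)-12-((tert-butyldimethylsilyl)oxy)-6,10-bis(((tert-butyldiphenylsilyl)oxy)methyl)-4-((4-methoxybenzyl)oxy)dodec-10-en-2-ynoate | COC(=O)C#C[C@H](OCc1ccc(OC)cc1)C[C@H](CO[Si](c1ccccc1)(c1ccccc1)C(C)(C)C)CCC/C(CO[Si](c1ccccc1)(c1ccccc1)C(C)(C)C)=C/CO[Si](C)(C)C(C)(C)C | intermediate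
32 | 2-(iodomethyl)-4,4,5,5-tetramethyl-1,3,2-dioxaborolane | CC1(C)OB(CI)OC1(C)C | starting material
33 | methyl (2E,4R,6R,10Z)-12-((tert-butyldimethylsilyl)oxy)-6,10-bis(((tert-butyldiphenylsilyl)oxy)methyl)-2-(diisobutylalumanyl)-4-((4-methoxybenzyl)oxy)dodeca-2,10-dienoate (Al cis to H7) | COC(=O)/C([Al](CC(C)C)CC(C)C)=C\[C@H](OCc1ccc(OC)cc1)C[C@H](CO[Si](c1ccccc1)(c1ccccc1)C(C)(C)C)CCC/C(CO[Si](c1ccccc1)(c1ccccc1)C(C)(C)C)=C/CO[Si](C)(C)C(C)(C)C | intermediate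
34 | methyl (2Z,4R,6R,10Z)-12-((tert-butyldimethylsilyl)oxy)-6,10-bis(((tert-butyldiphenylsilyl)oxy)methyl)-4-((4-methoxybenzyl)oxy)-2-((4,4,5,5-tetramethyl-1,3,2-dioxaborolan-2-yl)methyl)dodeca-2,10-dienoate | COC(=O)/C(CB1OC(C)(C)C(C)(C)O1)=C\[C@H](OCc1ccc(OC)cc1)C[C@H](CO[Si](c1ccccc1)(c1ccccc1)C(C)(C)C)CCC/C(CO[Si](c1ccccc1)(c1ccccc1)C(C)(C)C)=C/CO[Si](C)(C)C(C)(C)C | intermediate
35 | methyl (2Z,4R,6R,10Z)-6,10-bis(((tert-butyldiphenylsilyl)oxy)methyl)-12-hydroxy-4-((4-methoxybenzyl)oxy)-2-((4,4,5,5-tetramethyl-1,3,2-dioxaborolan-2-yl)methyl)dodeca-2,10-dienoate | COC(=O)/C(CB1OC(C)(C)C(C)(C)O1)=C\[C@H](OCc1ccc(OC)cc1)C[C@H](CO[Si](c1ccccc1)(c1ccccc1)C(C)(C)C)CCC/C(CO[Si](c1ccccc1)(c1ccccc1)C(C)(C)C)=C/CO | intermediate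
36 | methyl (2Z,4R,6R,10Z)-6,10-bis(((tert-butyldiphenylsilyl)oxy)methyl)-4-((4-methoxybenzyl)oxy)-12-oxo-2-((4,4,5,5-tetramethyl-1,3,2-dioxaborolan-2-yl)methyl)dodeca-2,10-dienoate | COC(=O)/C(CB1OC(C)(C)C(C)(C)O1)=C\[C@H](OCc1ccc(OC)cc1)C[C@H](CO[Si](c1ccccc1)(c1ccccc1)C(C)(C)C)CCC/C(CO[Si](c1ccccc1)(c1ccccc1)C(C)(C)C)=C/C=O | intermediate
37 | ring-closed O-boryl hydroxy ester: cyclodec-4-ene closed at C6–C7, O6 bound to Bpin, C7 carrying C(=CH2)CO2Me, configurations at C6, C7, C8 and C10 as in 38 | COc1ccc(CO[C@@H]2C[C@H](CO[Si](c3ccccc3)(c3ccccc3)C(C)(C)C)CCC/C(CO[Si](c3ccccc3)(c3ccccc3)C(C)(C)C)=C/[C@H](OB3OC(C)(C)C(C)(C)O3)[C@H]2C(=C)C(=O)OC)cc1 | intermediate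
38 | (3aS,4R,6R,10Z,11aS)-6,10-bis(((tert-butyldiphenylsilyl)oxy)methyl)-4-((4-methoxybenzyl)oxy)-3-methylene-3a,4,5,6,7,8,9,11a-octahydrocyclodeca[b]furan-2(3H)-one | COc1ccc(CO[C@@H]2C[C@H](CO[Si](c3ccccc3)(c3ccccc3)C(C)(C)C)CCC/C(CO[Si](c3ccccc3)(c3ccccc3)C(C)(C)C)=C/[C@@H]3OC(=O)C(=C)[C@H]32)cc1 | intermediate
39 | (3aS,4R,6R,10Z,11aS)-6,10-bis(((tert-butyldiphenylsilyl)oxy)methyl)-4-hydroxy-3-methylene-3a,4,5,6,7,8,9,11a-octahydrocyclodeca[b]furan-2(3H)-one | O[C@@H]1C[C@H](CO[Si](c2ccccc2)(c2ccccc2)C(C)(C)C)CCC/C(CO[Si](c2ccccc2)(c2ccccc2)C(C)(C)C)=C/[C@@H]2OC(=O)C(=C)[C@H]21 | intermediate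
40 | methacryloyl chloride | CC(=C)C(=O)Cl | starting material
41 | (3aS,4R,6R,10Z,11aS)-6,10-bis(((tert-butyldiphenylsilyl)oxy)methyl)-3-methylene-2-oxo-2,3,3a,4,5,6,7,8,9,11a-decahydrocyclodeca[b]furan-4-yl methacrylate | C=C(C)C(=O)O[C@@H]1C[C@H](CO[Si](c2ccccc2)(c2ccccc2)C(C)(C)C)CCC/C(CO[Si](c2ccccc2)(c2ccccc2)C(C)(C)C)=C/[C@@H]2OC(=O)C(=C)[C@H]21 | intermediate
42 | (3aS,4R,6R,10Z,11aS)-6,10-bis(hydroxymethyl)-3-methylene-2-oxo-2,3,3a,4,5,6,7,8,9,11a-decahydrocyclodeca[b]furan-4-yl methacrylate (CNP0256084.5) | C=C(C)C(=O)O[C@@H]1C[C@H](CO)CCC/C(CO)=C/[C@@H]2OC(=O)C(=C)[C@H]21 | target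

**Step count and risk**

Total step count: 22. Longest linear sequence: 18 steps (1 → 42 through steps 1–7 and 12–22); the vinyl iodide branch (steps 8–11) is 4 steps.

The three steps most likely to fail are step 19, step 16 and step 3.

Step 19 (the proposed macrocyclising allylboration; the ring may not close, or the C7 face may be wrong). The fallback sets out from 15 and 23 and comes back at 38. It uses only known reactions: the lactone is made first by intermolecular allylboration, and the ring is closed last at C3–C4. Alcohol 15 is oxidised (Dess–Martin periodinane) to (2R,4R)-4-(((tert-butyldiphenylsilyl)oxy)methyl)-2-((4-methoxybenzyl)oxy)hept-6-enal F1. F1 is homologated with 27 (K2CO3, MeOH) to (3R,5R)-5-(((tert-butyldiphenylsilyl)oxy)methyl)-3-((4-methoxybenzyl)oxy)oct-7-en-1-yne F2. Deprotonation (n-BuLi) gives lithium acetylide F3, which is acylated with 29 to methyl (4R,6R)-6-(((tert-butyldiphenylsilyl)oxy)methyl)-4-((4-methoxybenzyl)oxy)non-8-en-2-ynoate F4. Syn hydroalumination (i-Bu2AlH, HMPA) gives alpha-alumino enoate F5, which is alkylated with 32 to methyl (2Z,4R,6R)-6-(((tert-butyldiphenylsilyl)oxy)methyl)-4-((4-methoxybenzyl)oxy)-2-((4,4,5,5-tetramethyl-1,3,2-dioxaborolan-2-yl)methyl)nona-2,8-dienoate F6. Separately, 23 is desilylated (PPTS, MeOH) to (E)-4-((tert-butyldiphenylsilyl)oxy)-3-iodobut-2-en-1-ol F7 and oxidised (MnO2) to (E)-4-((tert-butyldiphenylsilyl)oxy)-3-iodobut-2-enal F8. The known intermolecular Sc(OTf)3-catalysed allylboration of F8 with F6 passes through O-boryl hydroxy ester F9 and lactonises to (4S,5R)-4-((1R,3R)-3-(((tert-butyldiphenylsilyl)oxy)methyl)-1-((4-methoxybenzyl)oxy)hex-5-en-1-yl)-5-((E)-3-((tert-butyldiphenylsilyl)oxy)-2-iodoprop-1-en-1-yl)-3-methylenedihydrofuran-2(3H)-one F10; the anti relationship follows from the boronate geometry, and diastereomers at C7 are separated if needed. Hydroboration of the terminal alkene of F10 with 9-BBN gives B-alkyl-9-BBN borane F11. An intramolecular B-alkyl Suzuki–Miyaura coupling (PdCl2(dppf), AsPh3, Cs2CO3, DMF/THF/H2O, high dilution) then closes C3–C4 to give 38.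

Step 16 (hydroalumination and borylmethylation; the vinylalane may lose its geometry or alkylate poorly). The fallback sets out from 31 and comes back at 34. Syn hydrostannation of 31 with 17 (Pd(PPh3)4, THF, 0 °C) gives methyl (2E,4R,6R,10Z)-12-((tert-butyldimethylsilyl)oxy)-6,10-bis(((tert-butyldiphenylsilyl)oxy)methyl)-4-((4-methoxybenzyl)oxy)-2-(tributylstannyl)dodeca-2,10-dienoate F12, with tin on the ester-bearing carbon and cis to H7. Iododestannylation with 22 gives methyl (2E,4R,6R,10Z)-12-((tert-butyldimethylsilyl)oxy)-6,10-bis(((tert-butyldiphenylsilyl)oxy)methyl)-2-iodo-4-((4-methoxybenzyl)oxy)dodeca-2,10-dienoate F13 with retention. Negishi coupling (Pd(PPh3)4, THF) with (pinacolatoboryl)methylzinc iodide F14, made from 32 and Zn, gives 34 with the same geometry.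

Step 3 (kinetic protonation; the cis:trans ratio may be low). The fallback sets out from 6 and comes back at 8. It replaces ionic protonation by radical hydrogen-atom transfer. Enolate 7 (from 6 and LiN(i-Pr)2) is trapped with PhSeBr to give (3S,5R)-3-allyl-3-(phenylselanyl)-5-((trityloxy)methyl)dihydrofuran-2(3H)-one F15. Reductive deselenation (Bu3SnH, Et3B/air, toluene, −78 °C) delivers the hydrogen atom to the planar lactone radical anti to CH2OTr and gives 8.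

**Further compounds**

F1 | step 19 | (2R,4R)-4-(((tert-butyldiphenylsilyl)oxy)methyl)-2-((4-methoxybenzyl)oxy)hept-6-enal | O=C[C@H](OCc1ccc(OC)cc1)C[C@H](CO[Si](c1ccccc1)(c1ccccc1)C(C)(C)C)CC=C
F2 | step 19 | (3R,5R)-5-(((tert-butyldiphenylsilyl)oxy)methyl)-3-((4-methoxybenzyl)oxy)oct-7-en-1-yne | C#C[C@H](OCc1ccc(OC)cc1)C[C@H](CO[Si](c1ccccc1)(c1ccccc1)C(C)(C)C)CC=C
F3 | step 19 | lithium acetylide of F2 | [Li]C#C[C@H](OCc1ccc(OC)cc1)C[C@H](CO[Si](c1ccccc1)(c1ccccc1)C(C)(C)C)CC=C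
F4 | step 19 | methyl (4R,6R)-6-(((tert-butyldiphenylsilyl)oxy)methyl)-4-((4-methoxybenzyl)oxy)non-8-en-2-ynoate | COC(=O)C#C[C@H](OCc1ccc(OC)cc1)C[C@H](CO[Si](c1ccccc1)(c1ccccc1)C(C)(C)C)CC=C
F5 | step 19 | alpha-alumino enoate from F4, methyl (2E,4R,6R)-6-(((tert-butyldiphenylsilyl)oxy)methyl)-2-(diisobutylalumanyl)-4-((4-methoxybenzyl)oxy)nona-2,8-dienoate | COC(=O)/C([Al](CC(C)C)CC(C)C)=C\[C@H](OCc1ccc(OC)cc1)C[C@H](CO[Si](c1ccccc1)(c1ccccc1)C(C)(C)C)CC=C
F6 | step 19 | methyl (2Z,4R,6R)-6-(((tert-butyldiphenylsilyl)oxy)methyl)-4-((4-methoxybenzyl)oxy)-2-((4,4,5,5-tetramethyl-1,3,2-dioxaborolan-2-yl)methyl)nona-2,8-dienoate | COC(=O)/C(CB1OC(C)(C)C(C)(C)O1)=C\[C@H](OCc1ccc(OC)cc1)C[C@H](CO[Si](c1ccccc1)(c1ccccc1)C(C)(C)C)CC=C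
F7 | step 19 | (E)-4-((tert-butyldiphenylsilyl)oxy)-3-iodobut-2-en-1-ol | OC/C=C(/I)CO[Si](c1ccccc1)(c1ccccc1)C(C)(C)C
F8 | step 19 | (E)-4-((tert-butyldiphenylsilyl)oxy)-3-iodobut-2-enal | O=C/C=C(/I)CO[Si](c1ccccc1)(c1ccccc1)C(C)(C)C
F9 | step 19 | O-boryl hydroxy ester from F6 and F8 (open-chain allylboration adduct, O6 bound to Bpin) | COC(=O)C(=C)[C@H]([C@@H](OB1OC(C)(C)C(C)(C)O1)/C=C(/I)CO[Si](c1ccccc1)(c1ccccc1)C(C)(C)C)[C@H](OCc1ccc(OC)cc1)C[C@H](CO[Si](c1ccccc1)(c1ccccc1)C(C)(C)C)CC=C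
F10 | step 19 | (4S,5R)-4-((1R,3R)-3-(((tert-butyldiphenylsilyl)oxy)methyl)-1-((4-methoxybenzyl)oxy)hex-5-en-1-yl)-5-((E)-3-((tert-butyldiphenylsilyl)oxy)-2-iodoprop-1-en-1-yl)-3-methylenedihydrofuran-2(3H)-one | COc1ccc(CO[C@H](C[C@H](CO[Si](c2ccccc2)(c2ccccc2)C(C)(C)C)CC=C)[C@@H]2C(=C)C(=O)O[C@H]2/C=C(/I)CO[Si](c2ccccc2)(c2ccccc2)C(C)(C)C)cc1
F11 | step 19 | B-alkyl-9-BBN borane from F10 (C3 bound to boron) | COc1ccc(CO[C@H](C[C@H](CO[Si](c2ccccc2)(c2ccccc2)C(C)(C)C)CCCB2C3CCCC2CCC3)[C@@H]2C(=C)C(=O)O[C@H]2/C=C(/I)CO[Si](c2ccccc2)(c2ccccc2)C(C)(C)C)cc1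
F12 | step 16 | methyl (2E,4R,6R,10Z)-12-((tert-butyldimethylsilyl)oxy)-6,10-bis(((tert-butyldiphenylsilyl)oxy)methyl)-4-((4-methoxybenzyl)oxy)-2-(tributylstannyl)dodeca-2,10-dienoate | COC(=O)/C([Sn](CCCC)(CCCC)CCCC)=C\[C@H](OCc1ccc(OC)cc1)C[C@H](CO[Si](c1ccccc1)(c1ccccc1)C(C)(C)C)CCC/C(CO[Si](c1ccccc1)(c1ccccc1)C(C)(C)C)=C/CO[Si](C)(C)C(C)(C)C
F13 | step 16 | methyl (2E,4R,6R,10Z)-12-((tert-butyldimethylsilyl)oxy)-6,10-bis(((tert-butyldiphenylsilyl)oxy)methyl)-2-iodo-4-((4-methoxybenzyl)oxy)dodeca-2,10-dienoate | COC(=O)/C(I)=C\[C@H](OCc1ccc(OC)cc1)C[C@H](CO[Si](c1ccccc1)(c1ccccc1)C(C)(C)C)CCC/C(CO[Si](c1ccccc1)(c1ccccc1)C(C)(C)C)=C/CO[Si](C)(C)C(C)(C)C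
F14 | step 16 | (pinacolatoboryl)methylzinc iodide | CC1(C)OB(C[Zn]I)OC1(C)C
F15 | step 3 | (3S,5R)-3-allyl-3-(phenylselanyl)-5-((trityloxy)methyl)dihydrofuran-2(3H)-one | O=C1O[C@@H](COC(c2ccccc2)(c2ccccc2)c2ccccc2)C[C@]1(CC=C)[Se]c1ccccc1
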